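Remark on the chemistry (assumption): cembrane numbering is used throughout. C1–C14 are the ring carbons, C15 is the second olefinic carbon of the dihydrofuran, C16 its OCH2 carbon, C17 the acetoxymethyl carbon, and C18, C19, C20 the methyl groups on C4, C8, C12. In this numbering the target is (2S,7S,8S). TBS = tert-butyldimethylsilyl.

## Analysis of the target

The target (29) is a cembranoid: a 14-membered carbocycle (C1–C14) fused along C1–C2 to a 2,5-dihydrofuran. The ring oxygen bridges C2 and C16, and the tetrasubstituted C1=C15 double bond carries the acetoxymethyl carbon C17. The macrocycle holds two E-trisubstituted olefins (C3=C4 with methyl C18, C11=C12 with methyl C20) and a trans-trisubstituted epoxide at C7–C8 (methyl C19 on C8). There are three stereocentres, C2 (S), C7 (S) and C8 (S). C7 and C8 are vicinal and come as a pair from one epoxidation, but C2 lies five bonds from C7, so no substrate relay can be counted on and each unit needs its own reagent control. The sensitive groups are the doubly allylic C2–O bond (it ionises easily), the epoxide, which faces the C11=C12 olefin across the ring and invites acid-triggered transannular cyclisation, and the primary allylic acetate (labile to hydride, base and zerovalent palladium). The hard parts are closing a 14-membered ring with a defined trisubstituted olefin geometry, the remote C2/C7–C8 relationship, and telling apart the two oxygenated carbons C16 and C17 on C15. The plan rests on the position of the C3=C4 olefin directly beside the C2 oxygen. Read backwards it is a C3≡C4 cycloalkyne, whose propargylic C2 hydroxyl can send hydride to C3 and place a metal, then the methyl group, on C4 with the E geometry fixed by a cyclic intermediate.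

## Retrosynthetic reasoning

**C17–OAc and O–C16 (29 ⇒ 28 ⇒ 26).** The acetate is traced to displacement of the allylic sulfonate 28, and the ring ether bond to an intramolecular etherification of triol 26 through bis-sulfonate 27. C16 and C17 are equivalent arms on C15 until the C2 hydroxyl picks the one that is cis to it across C1=C15. Both arms can therefore be carried identically, and the tetrasubstituted olefin never has a geometry to control. The C2–O bond is not broken, so the forward step only has to sulfonylate the primary hydroxyls in preference to the secondary one.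

**C4–C18 and C3–H/C4–I (26 ⇒ 25 ⇒ 23).** The methyl group is cut off as a cross-coupling on alkenyl iodide 25, and 25 is traced to the propargylic alcohol 23 by anti hydrometalation through alanate 24. Cutting here turns the E-trisubstituted olefin into a triple bond. The geometry is then fixed by a five-membered oxa-aluminacycle (aluminium must sit cis to C2) and not by the thermodynamics of a macrocyclic olefin-forming step.

**C3≡C4, the ring-closing bond (23 ⇒ 22 ⇒ 21).** The 14-membered ring is opened at the triple bond to give diyne 21, with both alkynes methyl-capped. This is the right place for three reasons. A linear four-atom C2–C3≡C4–C5 unit fits a 14-membered ring without strain. Every other unsaturation in the molecule is olefinic and is ignored by an alkylidyne. The only by-product is volatile 2-butyne (4). All three hydroxyls are masked as TBS ethers, so that one desilylation frees them and no acid is needed once epoxide and olefins share a ring.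

**C2 stereocentre and C2–C3 (21 ⇒ 20 ⇒ 19 ⇒ 17 + 18).** The silyl ether goes back to alcohol 20, and its C2–H bond to a catalyst-controlled reduction of ynone 19. The C2–C3 bond is cut to Weinreb amide 17 and propynylmagnesium bromide (18). C2 is thus set before the ring exists and independently of the distant epoxide.

**C14–C1 (17 ⇒ 9 + 15, via 16).** The sp3–sp2 bond between the two halves is cut to the alkylborane 16, made from diene 9, and the bromo enamide 15. The junction is an unfunctionalised CH2–CH2 unit, and 15 is symmetric at C15, so the coupling cannot give olefin isomers.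

**C1=C15 and C1–Br (15 ⇒ 13 ⇒ 11 + 12; 11 ⇒ 10).** The tetrasubstituted olefin is traced to an olefination of the symmetric ketone 11 with phosphonate 12. The bromine comes from bromination–dehydrobromination of 13 through 14, and 11 from dihydroxyacetone dimer (10).

**C13=C14 and C13 oxidation (9 ⇒ 8 ⇒ 7 ⇒ 6).** The terminal vinyl carbon C14 is cut by a methylenation of enal 8. The enal is traced through alcohol 7 to allylic oxidation of the E-methyl group of the prenyl terminus of 6, the standard way to reach C13 in a geranyl chain.

**C5–C6 and the epoxide (6 ⇒ 3 + 4 via 5; 3 ⇒ 2 ⇒ 1).** The C5–C6 bond is cut to the epoxy triflate 3 and lithiated 2-butyne (5, from 4). This brings in C4, C5 and the methyl cap in one step. C7 and C8 come from a Sharpless epoxidation of geraniol (1), whose allylic hydroxyl then becomes the leaving group.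

## Alternatives that were turned down

**Alternative 1:** oxypalladation–carbonylation of an allenol.
- Disconnection: the O–C16 ether bond and the C15–C17 bond are cut together. The dihydrofuran and the acetoxymethyl carbon both arise on a finished 14-membered ring from allenol A2 (free C2 hydroxyl beside an exocyclic C1=C15=C16 allene).
- Forward key step: PdCl2 (divalent palladium) activates the allene, the C2 oxygen adds to the terminal carbon C16, the alkenylpalladium at C15 inserts CO, and MeOH releases the methyl ester A1. CuCl2 returns the palladium to the divalent state.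
- For it: alkoxycarbonylative cyclisation of α-allenols to 2,5-dihydrofuran-3-carboxylates is an established reaction type. The C2–O bond is not broken. Ring and C17 appear in one step, leaving only ester reduction and acetylation. On this point it is stronger than the chosen end game, which needs a triol, a double sulfonylation and a displacement, and carries two protected arms from the start.
- Against it: the step does not solve A2 itself. A2 is a macrocyclic alcohol that is both allylic and allenylic, and its ring must be closed elsewhere with the C2 configuration and the C3=C4 geometry already correct. The oxidative medium (HCl is formed, CuCl2 is a chlorinating Lewis acid) threatens the epoxide through chlorohydrin formation or transannular attack by C11=C12. The two trisubstituted olefins are open to Wacker-type side reactions.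
- Comparison: the chosen route spends five steps after ring closure, but none is oxidative or acidic, and C2 is fixed by catalyst control before the ring exists. In place of the one-step annulation it offers a sequence in which each stereo-element is set by a separately controllable reaction.

**Alternative 2:** hetero-Pauson–Khand macro-annulation.
- Disconnection: three bonds at once, C1–C2, C15–C16 and C16–O. Carbocycle and butenolide form together from the acyclic ynal A4 and CO.
- Forward key step: [RhCl(CO)2]2 (monovalent rhodium) couples the C1≡C15 alkyne and the C2 aldehyde to an oxa-rhodacycle, CO inserts, and reductive elimination gives butenolide A3.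
- For it: the bond economy is the best of all four plans. Two rings and three bonds form in one step from a linear precursor with no protecting group on C2. In step count it would be clearly shorter than the chosen route.
- Against it: this reaction is dependable when a three- or four-atom tether holds alkyne and carbonyl together. Here twelve atoms separate them, so the oxidative cyclisation is entropically an intermolecular event. It must compete with alkyne oligomerisation, decarbonylation of the enal, and ordinary Pauson–Khand reaction with the olefins. C2 is created in the ring closure, five bonds from the nearest stereocentre, so both C2 epimers must be expected. A3 is also at the wrong oxidation level at C16. Taking a butenolide down to a dihydrofuran next to an epoxide gives back the steps saved.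
- Comparison: the chosen strategy is longer but separates the problems. C2 comes from a catalyst-controlled reduction, the ring from a metathesis with good precedent for 14-membered cycloalkynes, and the olefin geometry from a cyclic alanate. Here ring closure, a stereocentre and the heterocycle all hang on one macro-annulation without close precedent.

**Alternative 3:** C1–C2 closure by propargylchromium addition.
- Disconnection: the C1–C2 bond, the bond a biosynthesis-like closure of a linear precursor would form. The acyclic enal A6 carries a propargylic bromide at C16 on a C1≡C15 alkyne.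
- Forward key step: CrCl2 (divalent chromium, turned over by manganese metal) inserts into the C16–Br bond. The ambident organochromium adds through C1 to the C2 aldehyde (SE2′), closes the 14-membered ring and leaves the allenyl carbinol A5 (the same structure as A2).
- For it: chromium-mediated additions are highly chemoselective for aldehydes, tolerate olefins, and are well known as macrocyclisations. No protecting group is needed. In protecting-group economy it is better than the chosen route.
- Against it: C2 is again formed in the ring closure with no control element nearby. Correcting it on A5 by oxidation and asymmetric reduction of an allenyl vinyl ketone is unattractive. The organochromium can also deliver the homopropargylic isomer. A5 lacks C17, so the plan must continue with the oxidative carbonylation of Alternative 1 and inherits its conflict with the epoxide.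
- Comparison: two uncertain steps in a row (a stereo-random ring closure, then an oxidative carbonylation) stand against one uncertain but stereochemically neutral ring closure in the chosen route. There C2 is already (S) before cyclisation, and C17 is present from the start as one of two equivalent arms.

Key step: step 14

## Route

Step 1
Reactants: 1 geraniol
Product: 2 (2S,3S)-2,3-epoxygeraniol
Conditions: Ti(OiPr)4 (cat.), L-(+)-diethyl tartrate, tBuOOH, 4 Å MS, CH2Cl2, −20 °C
Reagents that add atoms: tert-butyl hydroperoxide, CC(C)(C)OO
Why: Sharpless asymmetric epoxidation; the titanium tartrate binds the allylic hydroxyl and delivers oxygen to one face of the 2,3-olefin, which with L-(+)-tartrate gives the (2S,3S)-epoxide (later C7 and C8). The 6,7-olefin has no directing hydroxyl and is left alone.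

Step 2
Reactants: 2 (2S,3S)-2,3-epoxygeraniol
Product: 3 epoxygeranyl triflate
Conditions: Tf2O, 2,6-lutidine, CH2Cl2, −78 °C (used crude)
Reagents that add atoms: trifluoromethanesulfonic anhydride, O=S(=O)(OS(=O)(=O)C(F)(F)F)C(F)(F)F
Why: O-sulfonylation of the primary alcohol at low temperature; the adjacent epoxide oxygen disfavours ionisation, so the triflate should survive a cold work-up and be used at once.

Step 3
Reactants: 3 epoxygeranyl triflate; 4 2-butyne
Product: 6 epoxy enyne with the C4≡C–CH3 alkyne, via 1-lithio-2-butyne 5 (not isolated)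
Conditions: 4 (excess), n-BuLi, TMEDA, THF, −78 to 0 °C; then 3, −78 °C
Reagents that add atoms: none
Why: SN2 alkylation; the CH2 terminus of 5 displaces the primary triflate at −78 °C, where the trisubstituted epoxide does not react. The C7 and C8 centres are not involved.

Step 4
Reactants: 6 epoxy enyne
Product: 7 E-allylic alcohol (C13–OH)
Conditions: SeO2 (cat.), tBuOOH, CH2Cl2, 0 °C to rt
Reagents that add atoms: selenium dioxide, O=[Se]=O; tert-butyl hydroperoxide, CC(C)(C)OO
Why: Selenium dioxide allylic oxidation (ene reaction, then [2,3]-sigmatropic shift) takes the E-methyl group of the gem-dimethyl olefin, which is much more reactive than the propargylic positions of the internal alkyne. Any enal 8 formed alongside is carried into step 5 with 7.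

Step 5
Reactants: 7 E-allylic alcohol
Product: 8 E-enal (C13 aldehyde)
Conditions: MnO2, CH2Cl2, rt
Reagents that add atoms: none
Why: MnO2 oxidises only the allylic alcohol; alkyne, epoxide and olefin geometry are unaffected.

Step 6
Reactants: 8 E-enal
Product: 9 (E)-diene with terminal vinyl group (C13=C14)
Conditions: Ph3PCH3Br, KN(SiMe3)2, THF, −78 to 0 °C
Reagents that add atoms: methyltriphenylphosphonium bromide, C[P+](c1ccccc1)(c1ccccc1)c1ccccc1.[Br-]
Why: Wittig methylenation; the non-stabilised ylide adds 1,2 to the enal and brings in C14. Epoxide and alkyne are inert to it.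

Step 7
Reactants: 10 1,3-dihydroxyacetone dimer
Product: 11 1,3-bis(TBS-oxy)propan-2-one
Conditions: TBSCl, imidazole, DMF, rt
Reagents that add atoms: tert-butyldimethylsilyl chloride, CC(C)(C)[Si](C)(C)Cl
Why: The dimer dissociates in DMF and the monomeric ketone is silylated at both primary hydroxyls.

Step 8
Reactants: 11 1,3-bis(TBS-oxy)propan-2-one; 12 diethyl (N-methoxy-N-methylcarbamoylmethyl)phosphonate
Product: 13 alkylidene Weinreb amide
Conditions: NaH, THF, 0 °C to rt
Reagents that add atoms: none
Why: Horner–Wadsworth–Emmons olefination of an electrophilic α,α′-dioxygenated ketone; the ketone is symmetric, so the new C1=C15 olefin has no geometry.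

Step 9
Reactants: 13 alkylidene Weinreb amide
Product: 15 α-bromo alkylidene Weinreb amide, via dibromide 14 (not isolated)
Conditions: Br2, CH2Cl2, −78 to 0 °C; then Et3N, 0 °C to rt
Reagents that add atoms: bromine, BrBr
Why: Bromine adds across the enamide, and triethylamine removes HBr through the acidic C1–H (E1cB-like), which returns the conjugated olefin with bromine on C1. The buffered medium spares the silyl ethers.

Step 10
Reactants: 9 (E)-diene; 15 α-bromo alkylidene Weinreb amide
Product: 17 Weinreb amide with the C14–C1 bond, via B-alkyl-9-BBN borane 16 (not isolated)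
Conditions: 9-BBN, THF, 0 °C to rt; then 15, PdCl2(dppf) (cat.), AsPh3, Cs2CO3, DMF/H2O, rt
Reagents that add atoms: none
Why: 9-BBN hydroborates the monosubstituted terminus of the diene anti-Markovnikov, faster than the trisubstituted olefin or the internal alkyne. B-alkyl Suzuki–Miyaura coupling with the electron-poor alkenyl bromide then forms C14–C1. Because 15 is symmetric at C15, no olefin isomer can arise.

Step 11
Reactants: 17 Weinreb amide; 18 1-propynylmagnesium bromide
Product: 19 ynone (C2 ketone)
Conditions: THF, −20 to 0 °C; cold aq. NH4Cl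
Reagents that add atoms: none
Why: Weinreb ketone synthesis; the chelated tetrahedral adduct prevents over-addition, and the cold quench keeps the released amine from adding to the ynone.

Step 12
Reactants: 19 ynone
Product: 20 (S)-propargylic alcohol
Conditions: Ru[(R,R)-TsNCH(Ph)CH(Ph)NH](p-cymene) (cat.), iPrOH, rt
Reagents that add atoms: none
Why: Noyori asymmetric transfer hydrogenation; the divalent ruthenium hydride reduces only the carbonyl by an outer-sphere H/H transfer. The slim alkynyl group takes the site beside the arene ligand and the twisted tetrasubstituted alkenyl group behaves as the bulky alkyl partner. With the (R,R)-ligand hydride should enter on the Re face (O > C1 > C3) and set C2 as (S).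

Step 13
Reactants: 20 (S)-propargylic alcohol
Product: 21 tris-TBS diyne
Conditions: TBSCl, imidazole, DMAP (cat.), DMF, rt
Reagents that add atoms: tert-butyldimethylsilyl chloride, CC(C)(C)[Si](C)(C)Cl
Why: Silylation of the secondary propargylic alcohol under non-acidic conditions that do not touch the epoxide; the catalyst of step 14 needs the hydroxyl masked.

Step 14
Reactants: 21 tris-TBS diyne
Product: 22 14-membered C3≡C4 cycloalkyne
Conditions: Mo(≡CC6H4-4-OMe)(OSiPh3)3 (cat.), 5 Å MS, toluene (2 mM), rt to 60 °C
Reagents that add atoms: none
Why: The hexavalent molybdenum alkylidyne adds to the unhindered C4≡C–CH3 alkyne in a [2+2] step, and cycloreversion of the metallacyclobutadiene puts the metal on C4; the same [2+2]/retro-[2+2] sequence with the C3≡C–CH3 alkyne forms C3≡C4 and a methyl-bearing alkylidyne that goes on to release 2-butyne (4). The closest known reaction type is ring-closing alkyne metathesis of bis(methyl-capped) diynes to large cycloalkynes that carry propargylic silyl ethers, run with triarylsilanolate molybdenum alkylidynes. The 14-membered carbocycle is closed end to end between the two chain termini, with the new triple bond endocyclic, and no other ring forms. No stereocentre is created; C2, C7 and C8 are untouched and a triple bond has no geometry. The first selectivity needed is ring closure over oligomerisation, secured by high dilution, the reversibility of acyclic metathesis, trapping of 2-butyne by the sieves, and a strain-free product in which the linear C2–C3≡C4–C5 unit is spanned by a chain hinged at the E-olefin, the epoxide and sp2 C1. The second is chemoselectivity: alkylidynes do not engage the tri- and tetrasubstituted olefins, and the silanolate ligands keep the metal mild enough for the epoxide and silyl ethers. Initiation at the open C4 end followed by closure onto the hindered C3 end is the expected order.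

Step 15
Reactants: 22 cycloalkyne
Product: 23 triol cycloalkyne
Conditions: Bu4NF, THF, 0 °C to rt
Reagents that add atoms: none
Why: Fluoride cleaves all three Si–O bonds; epoxide, alkyne and olefins are inert to it, and no acid is used.

Step 16
Reactants: 23 triol cycloalkyne
Product: 25 (Z)-C4 alkenyl iodide, via cyclic alkenylalanate 24 (not isolated)
Conditions: NaAlH2(OCH2CH2OMe)2 (excess), THF, 0 °C to rt; EtOAc; then I2, THF, −78 to 0 °C
Reagents that add atoms: iodine, II
Why: Hydroxyl-directed trans-hydroalumination; the C2 alkoxyaluminium hydride delivers hydride to C3 and aluminium to C4 in a five-membered oxa-aluminacycle, so aluminium is cis to C2. Iodine then cleaves the C–Al bond with retention. An isolated trisubstituted epoxide and the tetrasubstituted olefin should not be reduced at 0 °C.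

Step 17
Reactants: 25 (Z)-alkenyl iodide
Product: 26 triol with E-C3=C4 olefin (C18 methyl in place)
Conditions: Me2Zn (excess), Pd(PPh3)4 (cat.), THF, 0 °C to rt
Reagents that add atoms: dimethylzinc, C[Zn]C
Why: Negishi coupling; oxidative addition to zerovalent palladium, methyl transfer from zinc and reductive elimination all go with retention, which turns the (Z)-iodide into the E-olefin. The hydroxyls are only converted to zinc alkoxides by the excess reagent.

Step 18
Reactants: 26 triol
Product: 28 dihydrofuran C17 tosylate, via bis-tosylate 27 (not isolated)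
Conditions: Ts2O, Et3N, DMAP (cat.), CH2Cl2, −20 °C to rt (used crude)
Reagents that add atoms: p-toluenesulfonic anhydride, Cc1ccc(cc1)S(=O)(=O)OS(=O)(=O)c1ccc(C)cc1
Why: The two primary allylic hydroxyls are sulfonylated ahead of the hindered secondary one. The C2 hydroxyl then displaces the tosyloxymethyl arm held cis to it by the C1=C15 olefin (5-exo-tet Williamson etherification), and the trans arm cannot react. The C2–O bond is not broken, so C2 stays (S).

Step 19
Reactants: 28 dihydrofuran C17 tosylate
Product: 29 target acetate
Conditions: CsOAc, DMF, rt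
Reagents that add atoms: cesium acetate, CC(=O)[O-].[Cs+]
Why: SN2 displacement of the primary allylic tosylate by acetate; SN2′ attack would have to occur at the fully substituted C1 and is disfavoured.

## Compound list

1 | geraniol, (2E)-3,7-dimethylocta-2,6-dien-1-ol | CC(C)=CCC/C(C)=C/CO | starting material
2 | [(2S,3S)-3-methyl-3-(4-methylpent-3-en-1-yl)oxiran-2-yl]methanol | CC(C)=CCC[C@]1(C)O[C@H]1CO | intermediate
3 | [(2S,3S)-3-methyl-3-(4-methylpent-3-en-1-yl)oxiran-2-yl]methyl trifluoromethanesulfonate | CC(C)=CCC[C@]1(C)O[C@H]1COS(=O)(=O)C(F)(F)F | intermediate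
4 | 2-butyne | CC#CC | starting material
5 | 1-lithio-2-butyne | [Li]CC#CC | intermediate
6 | (2S,3S)-2-methyl-2-(4-methylpent-3-en-1-yl)-3-(pent-3-yn-1-yl)oxirane | CC(C)=CCC[C@]1(C)O[C@H]1CCC#CC | intermediate
7 | (2E)-2-methyl-5-[(2S,3S)-2-methyl-3-(pent-3-yn-1-yl)oxiran-2-yl]pent-2-en-1-ol | OC/C(C)=C/CC[C@]1(C)O[C@H]1CCC#CC | intermediate
8 | (2E)-2-methyl-5-[(2S,3S)-2-methyl-3-(pent-3-yn-1-yl)oxiran-2-yl]pent-2-enal | O=C/C(C)=C/CC[C@]1(C)O[C@H]1CCC#CC | intermediate
9 | (2S,3S)-2-methyl-2-[(3E)-4-methylhexa-3,5-dien-1-yl]-3-(pent-3-yn-1-yl)oxirane | C=C/C(C)=C/CC[C@]1(C)O[C@H]1CCC#CC | intermediate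
10 | 1,3-dihydroxyacetone dimer, 2,5-bis(hydroxymethyl)-1,4-dioxane-2,5-diol | OCC1(O)COC(O)(CO)CO1 | starting material
11 | 1,3-bis[(tert-butyldimethylsilyl)oxy]propan-2-one | CC(C)(C)[Si](C)(C)OCC(=O)CO[Si](C)(C)C(C)(C)C | intermediate
12 | diethyl (N-methoxy-N-methylcarbamoylmethyl)phosphonate | CCOP(=O)(OCC)CC(=O)N(C)OC | starting material
13 | 4-(TBS-oxy)-3-(TBS-oxymethyl)-N-methoxy-N-methylbut-2-enamide | CON(C)C(=O)C=C(CO[Si](C)(C)C(C)(C)C)CO[Si](C)(C)C(C)(C)C | intermediate
14 | 2,3-dibromo-4-(TBS-oxy)-3-(TBS-oxymethyl)-N-methoxy-N-methylbutanamide (racemic) | CON(C)C(=O)C(Br)C(Br)(CO[Si](C)(C)C(C)(C)C)CO[Si](C)(C)C(C)(C)C | intermediate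
15 | 2-bromo-4-(TBS-oxy)-3-(TBS-oxymethyl)-N-methoxy-N-methylbut-2-enamide | CON(C)C(=O)C(Br)=C(CO[Si](C)(C)C(C)(C)C)CO[Si](C)(C)C(C)(C)C | intermediate
16 | 9-{(3E)-3-methyl-6-[(2S,3S)-2-methyl-3-(pent-3-yn-1-yl)oxiran-2-yl]hex-3-en-1-yl}-9-borabicyclo[3.3.1]nonane | B1(CC/C(C)=C/CC[C@]2(C)O[C@H]2CCC#CC)C3CCCC1CCC3 | intermediate
17 | (5E)-2-[1,3-bis(TBS-oxy)propan-2-ylidene]-N-methoxy-N,5-dimethyl-8-[(2S,3S)-2-methyl-3-(pent-3-yn-1-yl)oxiran-2-yl]oct-5-enamide | CON(C)C(=O)C(CC/C(C)=C/CC[C@]1(C)O[C@H]1CCC#CC)=C(CO[Si](C)(C)C(C)(C)C)CO[Si](C)(C)C(C)(C)C | intermediate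
18 | 1-propynylmagnesium bromide | CC#C[Mg]Br | starting material
19 | (8E)-5-[1,3-bis(TBS-oxy)propan-2-ylidene]-8-methyl-11-[(2S,3S)-2-methyl-3-(pent-3-yn-1-yl)oxiran-2-yl]undec-8-en-2-yn-4-one | CC#CC(=O)C(CC/C(C)=C/CC[C@]1(C)O[C@H]1CCC#CC)=C(CO[Si](C)(C)C(C)(C)C)CO[Si](C)(C)C(C)(C)C | intermediate
20 | (4S,8E)-5-[1,3-bis(TBS-oxy)propan-2-ylidene]-8-methyl-11-[(2S,3S)-2-methyl-3-(pent-3-yn-1-yl)oxiran-2-yl]undec-8-en-2-yn-4-ol | CC#C[C@H](O)C(CC/C(C)=C/CC[C@]1(C)O[C@H]1CCC#CC)=C(CO[Si](C)(C)C(C)(C)C)CO[Si](C)(C)C(C)(C)C | intermediate
21 | TBS ether of 20 at the C2 (S) oxygen; acyclic diyne with methyl-capped alkynes at C3 and C4 | CC#C[C@H](O[Si](C)(C)C(C)(C)C)C(CC/C(C)=C/CC[C@]1(C)O[C@H]1CCC#CC)=C(CO[Si](C)(C)C(C)(C)C)CO[Si](C)(C)C(C)(C)C | intermediate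
22 | 14-membered cycloalkyne: C3≡C4, (2S)-OTBS, (7S,8S)-epoxide, (11E)-olefin, C1=C15 bearing two CH2OTBS arms | CC(C)(C)[Si](C)(C)OCC(CO[Si](C)(C)C(C)(C)C)=C1CC/C(C)=C/CC[C@]2(C)O[C@H]2CCC#C[C@@H]1O[Si](C)(C)C(C)(C)C | intermediate
23 | triol cycloalkyne: as 22 with free C2, C16 and C17 hydroxyls | OCC(CO)=C1CC/C(C)=C/CC[C@]2(C)O[C@H]2CCC#C[C@@H]1O | intermediate
24 | sodium alkenylalanate: five-membered O(C2)–Al–C4=C3–C2 ring, Al bearing two 2-methoxyethoxy groups (primary hydroxyls drawn free; in the flask they are aluminium alkoxides too) | OCC(CO)=C1CC/C(C)=C/CC[C@]2(C)O[C@H]2CC/C3=C/[C@@H]1O[Al-]3(OCCOC)OCCOC.[Na+] | intermediate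
25 | (3Z)-4-iodo triol: (2S)-OH, C3=C4 with iodine on C4 cis to C2 | OCC(CO)=C1CC/C(C)=C/CC[C@]2(C)O[C@H]2CC/C(I)=C/[C@@H]1O | intermediate
26 | (2S,3E,7S,8S,11E)-triol with C4 methyl, free C2, C16 and C17 hydroxyls | OCC(CO)=C1CC/C(C)=C/CC[C@]2(C)O[C@H]2CC/C(C)=C/[C@@H]1O | intermediate
27 | C16,C17-bis(p-toluenesulfonate) of 26 | Cc1ccc(cc1)S(=O)(=O)OCC(COS(=O)(=O)c1ccc(C)cc1)=C1CC/C(C)=C/CC[C@]2(C)O[C@H]2CC/C(C)=C/[C@@H]1O | intermediate
28 | dihydrofuran-fused macrocycle with C17 p-toluenesulfonate | Cc1ccc(cc1)S(=O)(=O)OCC1=C2CC/C(C)=C/CC[C@]3(C)O[C@H]3CC/C(C)=C/[C@@H]2OC1 | intermediate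
29 | CNP0140293.1, the (2S,7S,8S) C17 acetate | CC(=O)OCC1=C2CC/C(C)=C/CC[C@]3(C)O[C@H]3CC/C(C)=C/[C@@H]2OC1 | target

## Step count and least certain steps

Total: 19 steps. Longest linear sequence: 16 steps (steps 1–6 and 10–19, from geraniol); steps 7–9 form a three-step side branch.

**Step 14 (key step).** The most likely failure is that the alkylidyne engages only the open C4 alkyne, while the C3 alkyne, α-branched by the silyl ether and the tetrasubstituted olefin, reacts too slowly. Dimerisation through the C4 ends and oligomerisation would then outrun ring closure, or the catalyst would decay first. The fallback moves the ring closure to C14–C1 and builds C2–C3≡C4 by acetylide addition; it sets out from 3 and returns at 22.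
- Alkylation of 3 with lithiated 1-(trimethylsilyl)propyne gives the silylalkyne F1.
- SeO2/tBuOOH gives the allylic alcohol F2, MnO2 the enal F3, and Wittig methylenation the diene F4.
- K2CO3 in MeOH frees the terminal alkyne F5.
- n-BuLi converts F5 into the lithium acetylide F6, which adds to Weinreb amide 15 to give the bromo ynone F7.
- Transfer hydrogenation with the (R,R)-catalyst of step 12 gives the (S)-alcohol F8, and TBSCl/imidazole gives the silyl ether F9.
- 9-BBN hydroborates the diene terminus to the borane F10, and PdCl2(dppf)/AsPh3/Cs2CO3 at high dilution (B-alkyl Suzuki–Miyaura macrocyclisation) closes C14–C1 to 22.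

**Step 3.** The ambident 2-butynyl anion may react through its allenyl terminus and give an allene isomer, or the epoxide may be opened. The fallback sets out from 3 and returns at 6. Lithiated 1-(triisopropylsilyl)propyne, whose bulky silyl group blocks the allenyl terminus, gives the silylalkyne F11. Bu4NF gives the terminal alkyne F12. n-BuLi gives the lithium acetylide F13, and methyl iodide then gives 6.

**Step 10.** Transmetalation and reductive elimination at a fully substituted alkenylpalladium centre may be slow, so that protodeboronation, β-hydride elimination or double hydroboration of the diene take over. The fallback forms the tetrasubstituted olefin by olefination; it sets out from 9 (through 16) and returns at 17. Oxidation of 16 with NaOH/H2O2 gives the primary alcohol F14, and I2/PPh3/imidazole gives the iodide F15. Alkylation of the sodium salt of 12 with F15 gives the substituted phosphonate F16. Horner–Wadsworth–Emmons reaction of F16 with ketone 11 (NaH, THF) gives 17.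

**Step 12.** Two π-substituents flank the ketone, so facial discrimination may be poor and the C2 configuration low in purity. The fallback sets C2 while making the C2–C3 bond; it sets out from 17 and returns at 20. iBu2AlH at −78 °C reduces the Weinreb amide to the enal F17. Enantioselective propynylation (propyne, Me2Zn, the ProPhenol enantiomer that delivers the alkynyl group to the Si face, O > C1 > H) gives 20 directly.

**Step 16.** Hydride may open the epoxide, or the three alkoxides may form poorly soluble aluminates that slow the directed addition and give incomplete iodination. The fallback avoids hydride; it sets out from 23 and returns at 25. Ruthenium-catalysed trans-hydrosilylation with [Cp*Ru(MeCN)3]PF6 (divalent ruthenium) and BnMe2SiH puts silicon on C4, distal to the hydroxyl, and gives the (Z)-alkenylsilane F18. Iododesilylation with N-iodosuccinimide proceeds with retention to 25.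

**Step 18.** The doubly allylic C2 hydroxyl may be sulfonylated and ionise, or the allylic sulfonate may decompose before acetate arrives. The fallback replaces sulfonate activation by redox dehydration; it sets out from 26 and returns at 29. Mitsunobu cyclodehydration (PPh3, diisopropyl azodicarboxylate) of the cis-ene-1,4-diol unit gives the dihydrofuran alcohol F19. Only the arm cis to C2 can close, and the other hydroxyl stays free. Ac2O/pyridine then gives 29.

## Further compounds

F1 | step 14 | (2S,3S)-2-methyl-2-(4-methylpent-3-en-1-yl)-3-[4-(trimethylsilyl)but-3-yn-1-yl]oxirane | CC(C)=CCC[C@]1(C)O[C@H]1CCC#C[Si](C)(C)C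
F2 | step 14 | (2E)-2-methyl-5-{(2S,3S)-2-methyl-3-[4-(trimethylsilyl)but-3-yn-1-yl]oxiran-2-yl}pent-2-en-1-ol | OC/C(C)=C/CC[C@]1(C)O[C@H]1CCC#C[Si](C)(C)C
F3 | step 14 | (2E)-2-methyl-5-{(2S,3S)-2-methyl-3-[4-(trimethylsilyl)but-3-yn-1-yl]oxiran-2-yl}pent-2-enal | O=C/C(C)=C/CC[C@]1(C)O[C@H]1CCC#C[Si](C)(C)C
F4 | step 14 | (2S,3S)-2-methyl-2-[(3E)-4-methylhexa-3,5-dien-1-yl]-3-[4-(trimethylsilyl)but-3-yn-1-yl]oxirane | C=C/C(C)=C/CC[C@]1(C)O[C@H]1CCC#C[Si](C)(C)C
F5 | step 14 | (2S,3S)-3-(but-3-yn-1-yl)-2-methyl-2-[(3E)-4-methylhexa-3,5-dien-1-yl]oxirane | C=C/C(C)=C/CC[C@]1(C)O[C@H]1CCC#C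
F6 | step 14 | lithium acetylide of F5 | C=C/C(C)=C/CC[C@]1(C)O[C@H]1CCC#C[Li]
F7 | step 14 | bromo ynone: C2 ketone, C3≡C4, C1–Br, two CH2OTBS arms, diene terminus | C=C/C(C)=C/CC[C@]1(C)O[C@H]1CCC#CC(=O)C(Br)=C(CO[Si](C)(C)C(C)(C)C)CO[Si](C)(C)C(C)(C)C
F8 | step 14 | (S)-propargylic alcohol from F7 | C=C/C(C)=C/CC[C@]1(C)O[C@H]1CCC#C[C@H](O)C(Br)=C(CO[Si](C)(C)C(C)(C)C)CO[Si](C)(C)C(C)(C)C
F9 | step 14 | TBS ether of F8 | C=C/C(C)=C/CC[C@]1(C)O[C@H]1CCC#C[C@H](O[Si](C)(C)C(C)(C)C)C(Br)=C(CO[Si](C)(C)C(C)(C)C)CO[Si](C)(C)C(C)(C)C
F10 | step 14 | B-alkyl-9-borabicyclo[3.3.1]nonane from F9 (boron on C14) | B1(CC/C(C)=C/CC[C@]2(C)O[C@H]2CCC#C[C@H](O[Si](C)(C)C(C)(C)C)C(Br)=C(CO[Si](C)(C)C(C)(C)C)CO[Si](C)(C)C(C)(C)C)C3CCCC1CCC3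
F11 | step 3 | (2S,3S)-2-methyl-2-(4-methylpent-3-en-1-yl)-3-[4-(triisopropylsilyl)but-3-yn-1-yl]oxirane | CC(C)=CCC[C@]1(C)O[C@H]1CCC#C[Si](C(C)C)(C(C)C)C(C)C
F12 | step 3 | (2S,3S)-3-(but-3-yn-1-yl)-2-methyl-2-(4-methylpent-3-en-1-yl)oxirane | CC(C)=CCC[C@]1(C)O[C@H]1CCC#C
F13 | step 3 | lithium acetylide of F12 | CC(C)=CCC[C@]1(C)O[C@H]1CCC#C[Li]
F14 | step 10 | (3E)-3-methyl-6-[(2S,3S)-2-methyl-3-(pent-3-yn-1-yl)oxiran-2-yl]hex-3-en-1-ol | OCC/C(C)=C/CC[C@]1(C)O[C@H]1CCC#CC
F15 | step 10 | (2S,3S)-2-[(3E)-6-iodo-4-methylhex-3-en-1-yl]-2-methyl-3-(pent-3-yn-1-yl)oxirane | ICC/C(C)=C/CC[C@]1(C)O[C@H]1CCC#CC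
F16 | step 10 | α-alkylated phosphonate: 12 carrying the C14–C5 chain on its α-carbon (mixture at that carbon) | CCOP(=O)(OCC)C(CC/C(C)=C/CC[C@]1(C)O[C@H]1CCC#CC)C(=O)N(C)OC
F17 | step 12 | C2 enal: (5E)-2-[1,3-bis(TBS-oxy)propan-2-ylidene]-5-methyl-8-[(2S,3S)-2-methyl-3-(pent-3-yn-1-yl)oxiran-2-yl]oct-5-enal | O=CC(CC/C(C)=C/CC[C@]1(C)O[C@H]1CCC#CC)=C(CO[Si](C)(C)C(C)(C)C)CO[Si](C)(C)C(C)(C)C
F18 | step 16 | (Z)-C4 benzyldimethylsilyl alkene triol (silicon cis to C2) | OCC(CO)=C1CC/C(C)=C/CC[C@]2(C)O[C@H]2CC/C([Si](C)(C)Cc3ccccc3)=C/[C@@H]1O
F19 | step 18 | dihydrofuran-fused macrocycle with free C17 hydroxyl | OCC1=C2CC/C(C)=C/CC[C@]3(C)O[C@H]3CC/C(C)=C/[C@@H]2OC1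
A1 | alternative 1 | macrocyclic methyl ester (C17 at the carboxylate level) | COC(=O)C1=C2CC/C(C)=C/CC[C@]3(C)O[C@H]3CC/C(C)=C/[C@@H]2OC1
A2 | alternative 1 | macrocyclic C2 allenol with exocyclic C1=C15=C16 allene | C=C=C1CC/C(C)=C/CC[C@]2(C)O[C@H]2CC/C(C)=C/[C@@H]1O
A3 | alternative 2 | butenolide-fused macrocycle (C16 lactone carbonyl, C17 TBS ether) | CC(C)(C)[Si](C)(C)OCC1=C2CC/C(C)=C/CC[C@]3(C)O[C@H]3CC/C(C)=C/[C@@H]2OC1=O
A4 | alternative 2 | acyclic ynal: C2 aldehyde, E-C3=C4, (7S,8S)-epoxide, C1≡C15 alkyne with C17 TBS-oxymethyl | CC(C)(C)[Si](C)(C)OCC#CCC/C(C)=C/CC[C@]1(C)O[C@H]1CC/C(C)=C/C=O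
A5 | alternative 3 | 14-membered C2 allenyl carbinol (same structure as A2) | C=C=C1CC/C(C)=C/CC[C@]2(C)O[C@H]2CC/C(C)=C/[C@@H]1O
A6 | alternative 3 | acyclic C2 enal with C16 propargylic bromide on the C1≡C15 alkyne | BrCC#CCC/C(C)=C/CC[C@]1(C)O[C@H]1CC/C(C)=C/C=O
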